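**Retrosynthetic overview**

- The strategy rests on the benzene ring of the target, which carries oxygen on C1′ and C3′ and the C15 chain on C5′ (chain numbered C1–C15 from the ring). This ring is one dehydrogenation and one decarboxylation away from the cyclohexane-1,3-dione ester 12, so it is built on the finished chain and no phenol ether is ever cleaved.
- Target 20 ⇐ triacetate 19 (aryl acetates removed selectively) ⇐ triol 18 ⇐ Z-alkene 17 ⇐ alkyne 16 (semihydrogenation of C8≡C9) ⇐ methyl resorcylate 14 ⇐ dione ester 12.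
- The only ring is formed once, in step 5, as a carbocycle from enone 9 and dimethyl malonate 10 (Michael bond C1–C6, Claisen bond C2–C3); it is aromatized in step 6.
- Enone 9 ⇐ aldehyde 7 + acetonylidene phosphorane 8; 7 ⇐ terminal alkene 5 ⇐ acetylide of silylated (R)-oct-1-yn-3-ol 2 + 9-bromonon-1-ene 3. The C10 stereocentre comes from 1 and is never touched; the Z-alkene is carried as the alkyne until bromine has been used.

Key step: step 5

Remark: the cyclohexanedione intermediates are drawn as keto tautomers; they are expected as enol/keto and ring-diastereomer mixtures, all of which converge at the aromatization.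

**Step 1**
Reactants: 1 (R)-oct-1-yn-3-ol
Product: 2 triisopropyl{[(3R)-oct-1-yn-3-yl]oxy}silane
Conditions: TIPSOTf, 2,6-lutidine, CH2Cl2, 0 °C → rt
Reagents that add atoms: triisopropylsilyl trifluoromethanesulfonate (TIPSOTf), CC(C)[Si](OS(=O)(=O)C(F)(F)F)(C(C)C)C(C)C
Why: O-silylation of a secondary alcohol with a silyl triflate leaves the C3–O bond and hence the R configuration untouched, and the bulky triisopropylsilyl (TIPS) ether is chosen because it must later outlast n-BuLi, hot methoxide, HBr in DMF and hot aqueous NaOH.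

**Step 2**
Reactants: 2 triisopropyl{[(3R)-oct-1-yn-3-yl]oxy}silane; 3 9-bromonon-1-ene
Product: 5 triisopropyl{[(12R)-heptadec-1-en-10-yn-12-yl]oxy}silane, via lithium acetylide 4 (not isolated)
Conditions: n-BuLi, THF, −78 °C; then 3, DMPU, −78 °C → rt
Reagents that add atoms: none
Why: Acetylide alkylation: the terminal alkyne C–H is the only proton n-BuLi removes at −78 °C, and the lithium acetylide displaces the primary bromide by SN2 in the presence of DMPU without involving the propargylic stereocentre.

**Step 3**
Reactants: 5 triisopropyl{[(12R)-heptadec-1-en-10-yn-12-yl]oxy}silane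
Product: 7 (11R)-11-(triisopropylsilyloxy)hexadec-9-ynal, via diol 6 (not isolated)
Conditions: OsO4 (cat.), NaIO4, 2,6-lutidine, dioxane/H2O (3:1), rt
Reagents that add atoms: OsO4, O=[Os](=O)(=O)=O (source of the aldehyde oxygen); NaIO4, [Na+].[O-]I(=O)(=O)=O (re-supplies that oxygen to osmium)
Why: Lemieux–Johnson oxidative cleavage: OsO4 dihydroxylates the terminal alkene far faster than the hindered internal alkyne, and NaIO4 cleaves diol 6 to the aldehyde while reoxidising osmium, with 2,6-lutidine suppressing over-oxidation.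

**Step 4**
Reactants: 7 (11R)-11-(triisopropylsilyloxy)hexadec-9-ynal; 8 1-(triphenylphosphoranylidene)propan-2-one
Product: 9 (3E,14R)-14-(triisopropylsilyloxy)nonadec-3-en-12-yn-2-one
Conditions: toluene, 80 °C
Reagents that add atoms: none
Why: Wittig olefination with a ketone-stabilised ylide should give the E-enone from the unhindered aliphatic aldehyde, and nothing else in 7 is electrophilic (either enone geometry would serve in step 5).

**Step 5**
Reactants: 9 (3E,14R)-14-(triisopropylsilyloxy)nonadec-3-en-12-yn-2-one; 10 dimethyl malonate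
Product: 12 methyl 2,4-dioxo-6-[(10R)-10-(triisopropylsilyloxy)pentadec-8-yn-1-yl]cyclohexane-1-carboxylate, via Michael adduct 11 (not isolated)
Conditions: NaOMe (1.2 equiv), MeOH, rt → 65 °C; then 1 M HCl, 0 °C (pH 3)
Reagents that add atoms: none
Why: Methoxide deprotonates dimethyl malonate and the soft, stabilised enolate adds 1,4 to C4 of enone 9 to give keto diester 11; proton exchange then delivers the C1 (methyl-side) enolate, which attacks one malonate ester carbonyl and expels methoxide (Claisen condensation), and the product is deprotonated at once to its stabilised 1,3-dicarbonyl sodium enolate, which drives all the reversible stages forward. The closest known reaction type is the Michael–Claisen annulation of dialkyl malonates with alk-3-en-2-ones that leads to 5-alkylcyclohexane-1,3-diones. The one ring formed (bonds C1–C6 and C2–C3, numbered from the ester-bearing carbon) closes in the 6-(enolendo)-exo-trig mode. The two new sp3 centres, ring C1 and C6, are not controlled (trans is expected after equilibration through the acidic C1–H) and both are flattened in step 6, while C10 of the chain is a spectator. The step needs 1,4- instead of 1,2-addition and closure through the methyl-side enolate: the first is secured by the soft malonate anion and the reversibility of carbonyl addition, the second because closure from the C3 enolate would give a four-membered ring, and the dialkyl alkyne and the TIPS ether are inert to methoxide.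

**Step 6**
Reactants: 12 methyl 2,4-dioxo-6-[(10R)-10-(triisopropylsilyloxy)pentadec-8-yn-1-yl]cyclohexane-1-carboxylate
Product: 14 methyl 2,4-dihydroxy-6-[(10R)-10-(triisopropylsilyloxy)pentadec-8-yn-1-yl]benzoate, via bromo diketo ester 13 (not isolated)
Conditions: Br2 (1.0 equiv, added dropwise), DMF, 0 °C → rt; then 80 °C
Reagents that add atoms: none
Why: Halogenative aromatization of a cyclic 1,3-dione ester: the enol of 12 is brominated at C3 much faster than bromine adds to a dialkyl alkyne, and on heating bromide 13 should lose HBr by 1,4-elimination through its C1=C2 enol and tautomerise to the resorcylate, the single equivalent of bromine being consumed before any electron-rich arene exists and DMF tempering the HBr so that the TIPS ether should survive.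

**Step 7**
Reactants: 14 methyl 2,4-dihydroxy-6-[(10R)-10-(triisopropylsilyloxy)pentadec-8-yn-1-yl]benzoate
Product: 16 5-[(10R)-10-(triisopropylsilyloxy)pentadec-8-yn-1-yl]benzene-1,3-diol, via resorcylic acid 15 (not isolated)
Conditions: NaOH, MeOH/H2O, reflux, Ar; then 1 M HCl (pH 4), 40 °C
Reagents that add atoms: none
Why: Saponification followed by decarboxylation of a 6-alkyl-β-resorcylic acid, which loses CO2 readily through its ipso-protonated keto tautomer (reverse Kolbe–Schmitt reaction); the internal alkyne and the alkyl TIPS ether are stable to aqueous hydroxide, and air is excluded to protect the resorcinolate.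

**Step 8**
Reactants: 16 5-[(10R)-10-(triisopropylsilyloxy)pentadec-8-yn-1-yl]benzene-1,3-diol
Product: 17 5-[(8Z,10R)-10-(triisopropylsilyloxy)pentadec-8-en-1-yl]benzene-1,3-diol
Conditions: H2 (1 atm), Pd/CaCO3 poisoned with Pb(OAc)2 (Lindlar catalyst), quinoline, EtOAc, rt
Reagents that add atoms: none
Why: Lindlar semihydrogenation delivers both hydrogens syn from the poisoned palladium surface to give the 8Z alkene, quinoline and monitored hydrogen uptake guard against over-reduction, and C10 is untouched and stays R because the alkenyl group still ranks between oxygen and pentyl.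

**Step 9**
Reactants: 17 5-[(8Z,10R)-10-(triisopropylsilyloxy)pentadec-8-en-1-yl]benzene-1,3-diol
Product: 18 5-[(8Z,10R)-10-hydroxypentadec-8-en-1-yl]benzene-1,3-diol
Conditions: Bu4NF (TBAF, 4 equiv), THF, rt, Ar; then 0.5 M HCl to pH 6
Reagents that add atoms: none
Why: Fluoride-induced desilylation breaks only the Si–O bond, so the allylic C10–O bond and its configuration are retained, and the excess of fluoride compensates for deprotonation of the two phenols.

**Step 10**
Reactants: 18 5-[(8Z,10R)-10-hydroxypentadec-8-en-1-yl]benzene-1,3-diol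
Product: 19 5-[(8Z,10R)-10-acetoxypentadec-8-en-1-yl]-1,3-phenylene diacetate
Conditions: Ac2O, pyridine, DMAP (cat.), CH2Cl2, 0 °C → rt
Reagents that add atoms: acetic anhydride, CC(=O)OC(C)=O
Why: DMAP-catalysed O-acylation with acetic anhydride esterifies both phenols and the secondary allylic alcohol at oxygen, with retention at C10.

**Step 11**
Reactants: 19 5-[(8Z,10R)-10-acetoxypentadec-8-en-1-yl]-1,3-phenylene diacetate
Product: 20 (6R,7Z)-15-(3,5-dihydroxyphenyl)pentadec-7-en-6-yl acetate
Conditions: pyrrolidine (2.5 equiv), CH2Cl2, 0 °C, Ar; then aq. NH4Cl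
Reagents that add atoms: none
Why: Chemoselective aminolysis: aryl acetates, with a phenoxide leaving group, react with a secondary amine far faster than a secondary alkyl acetate, so both phenols should be released while the C10 acetate stays.

**Compound list**

1 | (R)-oct-1-yn-3-ol | CCCCC[C@H](C#C)O | starting material
2 | triisopropyl{[(3R)-oct-1-yn-3-yl]oxy}silane | CCCCC[C@H](C#C)O[Si](C(C)C)(C(C)C)C(C)C | intermediate
3 | 9-bromonon-1-ene | BrCCCCCCCC=C | starting material
4 | [(3R)-3-(triisopropylsilyloxy)oct-1-yn-1-yl]lithium | CCCCC[C@H](C#C[Li])O[Si](C(C)C)(C(C)C)C(C)C | intermediate (not isolated)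
5 | triisopropyl{[(12R)-heptadec-1-en-10-yn-12-yl]oxy}silane | CCCCC[C@H](C#CCCCCCCCC=C)O[Si](C(C)C)(C(C)C)C(C)C | intermediate
6 | (12R)-12-(triisopropylsilyloxy)heptadec-10-yne-1,2-diol (C2 epimers) | CCCCC[C@H](C#CCCCCCCCC(O)CO)O[Si](C(C)C)(C(C)C)C(C)C | intermediate (not isolated)
7 | (11R)-11-(triisopropylsilyloxy)hexadec-9-ynal | CCCCC[C@H](C#CCCCCCCCC=O)O[Si](C(C)C)(C(C)C)C(C)C | intermediate
8 | 1-(triphenylphosphoranylidene)propan-2-one | CC(=O)C=P(c1ccccc1)(c1ccccc1)c1ccccc1 | starting material
9 | (3E,14R)-14-(triisopropylsilyloxy)nonadec-3-en-12-yn-2-one | CCCCC[C@H](C#CCCCCCCC/C=C/C(C)=O)O[Si](C(C)C)(C(C)C)C(C)C | intermediate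
10 | dimethyl malonate | COC(=O)CC(=O)OC | starting material
11 | dimethyl 2-[(14R)-2-oxo-14-(triisopropylsilyloxy)nonadec-12-yn-4-yl]propanedioate (C4 epimers) | CCCCC[C@H](C#CCCCCCCCC(CC(C)=O)C(C(=O)OC)C(=O)OC)O[Si](C(C)C)(C(C)C)C(C)C | intermediate (not isolated)
12 | methyl 2,4-dioxo-6-[(10R)-10-(triisopropylsilyloxy)pentadec-8-yn-1-yl]cyclohexane-1-carboxylate (ring diastereomers) | CCCCC[C@H](C#CCCCCCCCC1CC(=O)CC(=O)C1C(=O)OC)O[Si](C(C)C)(C(C)C)C(C)C | intermediate
13 | methyl 3-bromo-2,4-dioxo-6-[(10R)-10-(triisopropylsilyloxy)pentadec-8-yn-1-yl]cyclohexane-1-carboxylate | CCCCC[C@H](C#CCCCCCCCC1CC(=O)C(Br)C(=O)C1C(=O)OC)O[Si](C(C)C)(C(C)C)C(C)C | intermediate (not isolated)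
14 | methyl 2,4-dihydroxy-6-[(10R)-10-(triisopropylsilyloxy)pentadec-8-yn-1-yl]benzoate | CCCCC[C@H](C#CCCCCCCCc1cc(O)cc(O)c1C(=O)OC)O[Si](C(C)C)(C(C)C)C(C)C | intermediate
15 | 2,4-dihydroxy-6-[(10R)-10-(triisopropylsilyloxy)pentadec-8-yn-1-yl]benzoic acid | CCCCC[C@H](C#CCCCCCCCc1cc(O)cc(O)c1C(=O)O)O[Si](C(C)C)(C(C)C)C(C)C | intermediate (not isolated)
16 | 5-[(10R)-10-(triisopropylsilyloxy)pentadec-8-yn-1-yl]benzene-1,3-diol | CCCCC[C@H](C#CCCCCCCCc1cc(O)cc(O)c1)O[Si](C(C)C)(C(C)C)C(C)C | intermediate
17 | 5-[(8Z,10R)-10-(triisopropylsilyloxy)pentadec-8-en-1-yl]benzene-1,3-diol | CCCCC[C@H](/C=C\CCCCCCCc1cc(O)cc(O)c1)O[Si](C(C)C)(C(C)C)C(C)C | intermediate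
18 | 5-[(8Z,10R)-10-hydroxypentadec-8-en-1-yl]benzene-1,3-diol | CCCCC[C@H](/C=C\CCCCCCCc1cc(O)cc(O)c1)O | intermediate
19 | 5-[(8Z,10R)-10-acetoxypentadec-8-en-1-yl]-1,3-phenylene diacetate | CCCCC[C@H](/C=C\CCCCCCCc1cc(OC(C)=O)cc(OC(C)=O)c1)OC(C)=O | intermediate
20 | (6R,7Z)-15-(3,5-dihydroxyphenyl)pentadec-7-en-6-yl acetate | CCCCC[C@H](/C=C\CCCCCCCc1cc(O)cc(O)c1)OC(C)=O | target

**Step count and risks**

Total steps: 11. Longest linear sequence: 11 (steps 1–11 from 1; compounds 3, 8 and 10 are bought).

Steps most likely to fail: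

1. Step 6. Bromine or HBr may add to the C8–C9 triple bond, bromine may be transferred to the newly formed electron-rich ring, and the silyl ether may be lost to acid during the hot dehydrobromination. The fallback sets out from 12 and avoids halogen altogether. Double O-silylation (TBSOTf, Et3N, CH2Cl2, 0 °C) should give methyl 2,4-bis(tert-butyldimethylsilyloxy)-6-[(10R)-10-(triisopropylsilyloxy)pentadec-8-yn-1-yl]cyclohexa-1,3-diene-1-carboxylate F1. DDQ in toluene at rt should abstract hydride from C6, giving a cation stabilised by both silyloxy groups, and after proton loss methyl 2,4-bis(tert-butyldimethylsilyloxy)-6-[(10R)-10-(triisopropylsilyloxy)pentadec-8-yn-1-yl]benzoate F2. K2CO3 in MeOH at rt should then cleave only the two aryl silyl ethers, and the route is rejoined at 14.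

2. Step 5. The sequence may stop at the open-chain Michael adduct or revert by retro-Michael reaction, and methoxide may compete as a conjugate nucleophile or promote self-condensation of the methyl ketone, so that ring closure stays incomplete. The fallback sets out from 7 and exchanges the roles of the partners. Wittig olefination with methyl (triphenylphosphoranylidene)acetate (CH2Cl2, rt) should give methyl (2E,13R)-13-(triisopropylsilyloxy)octadec-2-en-11-ynoate F3. Methyl acetoacetate with NaOMe in refluxing MeOH should add through its central carbon to give dimethyl 2-acetyl-3-[(10R)-10-(triisopropylsilyloxy)pentadec-8-yn-1-yl]pentanedioate F4 (not isolated), whose acetyl methyl enolate closes onto the terminal ester in a Dieckmann-type condensation. After acidification this is the same dione ester, and the route is rejoined at 12.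

3. Step 7. Hydrolysis of the hydrogen-bonded, doubly ortho-substituted ester may be slow and force prolonged heating in hydroxide, during which the resorcinolate may be oxidised and the silyl ether eroded. The fallback sets out from 12 and removes the ester before the ring is aromatic and without hydroxide. Krapcho dealkoxycarbonylation (LiCl, wet DMSO, 140 °C) should pass through 2,4-dioxo-6-[(10R)-10-(triisopropylsilyloxy)pentadec-8-yn-1-yl]cyclohexane-1-carboxylic acid F5 (as its lithium salt, not isolated) to 5-[(10R)-10-(triisopropylsilyloxy)pentadec-8-yn-1-yl]cyclohexane-1,3-dione F6. Bromine (1.0 equiv) in DMF at 0 °C and then 80 °C should brominate C2 to give 2-bromo-5-[(10R)-10-(triisopropylsilyloxy)pentadec-8-yn-1-yl]cyclohexane-1,3-dione F7 (not isolated), which loses HBr and tautomerises, and the route is rejoined at 16.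

**Further compounds**

F1 | step 6 | methyl 2,4-bis(tert-butyldimethylsilyloxy)-6-[(10R)-10-(triisopropylsilyloxy)pentadec-8-yn-1-yl]cyclohexa-1,3-diene-1-carboxylate | CCCCC[C@H](C#CCCCCCCCC1CC(O[Si](C)(C)C(C)(C)C)=CC(O[Si](C)(C)C(C)(C)C)=C1C(=O)OC)O[Si](C(C)C)(C(C)C)C(C)C
F2 | step 6 | methyl 2,4-bis(tert-butyldimethylsilyloxy)-6-[(10R)-10-(triisopropylsilyloxy)pentadec-8-yn-1-yl]benzoate | CCCCC[C@H](C#CCCCCCCCc1cc(O[Si](C)(C)C(C)(C)C)cc(O[Si](C)(C)C(C)(C)C)c1C(=O)OC)O[Si](C(C)C)(C(C)C)C(C)C
F3 | step 5 | methyl (2E,13R)-13-(triisopropylsilyloxy)octadec-2-en-11-ynoate | CCCCC[C@H](C#CCCCCCCC/C=C/C(=O)OC)O[Si](C(C)C)(C(C)C)C(C)C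
F4 | step 5 | dimethyl 2-acetyl-3-[(10R)-10-(triisopropylsilyloxy)pentadec-8-yn-1-yl]pentanedioate | CCCCC[C@H](C#CCCCCCCCC(CC(=O)OC)C(C(C)=O)C(=O)OC)O[Si](C(C)C)(C(C)C)C(C)C
F5 | step 7 | 2,4-dioxo-6-[(10R)-10-(triisopropylsilyloxy)pentadec-8-yn-1-yl]cyclohexane-1-carboxylic acid | CCCCC[C@H](C#CCCCCCCCC1CC(=O)CC(=O)C1C(=O)O)O[Si](C(C)C)(C(C)C)C(C)C
F6 | step 7 | 5-[(10R)-10-(triisopropylsilyloxy)pentadec-8-yn-1-yl]cyclohexane-1,3-dione | CCCCC[C@H](C#CCCCCCCCC1CC(=O)CC(=O)C1)O[Si](C(C)C)(C(C)C)C(C)C
F7 | step 7 | 2-bromo-5-[(10R)-10-(triisopropylsilyloxy)pentadec-8-yn-1-yl]cyclohexane-1,3-dione | CCCCC[C@H](C#CCCCCCCCC1CC(=O)C(Br)C(=O)C1)O[Si](C(C)C)(C(C)C)C(C)C
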